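**Late readings.** At the last noon reading, 120 min, target stood at 79% and starting material at 11%. So each free catalyst charged had made 2.63 target. I called this Y: target formed per catalyst charged, a turnover number counted for target. The first-order constant of starting material read 0.0194 min⁻¹ early and 0.0181 min⁻¹ late. I saw no clear slowing, so this Y was a floor, with the catalyst apparently still working.

noon run (percent of the starting material charged)

| time / min | target / % | starting material / % |
|---|---|---|
| 6.00 | 6 | 86 |
| 20.0 | 27 | 66 |
| 30.0 | 35 | 54 |
| 50.0 | 51 | 39 |
| 80.0 | 71 | 23 |
| 90.0 | 75 | 20 |
| 120 | 79 | 11 |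

(scatter of a reading: 2 percentage points)

- the analysis behind the earlier runs scatters by 2 percentage points, standard deviation
- candidate steps: starting material + protic impurity -> quenched substrate; second substrate + free catalyst <-> catalyst intermediate B; reagent + catalyst intermediate B -> free catalyst + second product; starting material + free catalyst <-> catalyst intermediate A; free catalyst -> spent catalyst; reagent + catalyst intermediate A -> free catalyst + target
- the earlier runs do not show what temperature does; that part of a forecast is a guess
- no earlier run changes the charge of free catalyst; that part of a forecast is a guess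

**The decision.** The next flasks held half the noon catalyst.

| flask | starting material | second substrate | reagent | protic impurity | free catalyst | temperature | remark | time |
|---|---|---|---|---|---|---|---|---|
| noon | 0.050 M | 0.10 M | 0.15 M | 0.010 M | 15 mM | 20 °C | run made earlier |  |
| alder | 0.050 M | 0.100 M | 0.150 M | 0.0100 M | 7.5 mM | 20 °C |  | 10 h |
| maple | 0.050 M | 0.100 M | 0.150 M | 0.0100 M | 7.5 mM |  | at 20 °C until 3.0 h, from then on at 45 °C | 10 h |
| larch | 0.050 M | 0.100 M | 0.150 M | 0.0100 M | 7.5 mM | 45 °C |  | 10 h |

- the flask that comes out highest in amount of target, in percent of the starting material charged, or "all alike" when all lie within 1.5 percentage points (alder / maple / larch / all alike)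
- target at the end, in percent of the starting material charged, alder
- target at the end, in percent of the starting material charged, maple
- target at the end, in percent of the starting material charged, larch

Full conversion to target in them asked for Y = 6.67, 2.53 times the noon reading. Noon's Y at this charge gave 39.5% target. My working rule was a crossing. While catalyst lives, target can still rise with time. Once it is spent, target equals Y times catalyst charged over starting material charged, with temperature and the other charges held. No earlier run showed heat, and heat might shorten catalyst life. So I chose alder as the next run, at 20 °C, and committed only to target in alder above that floor.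

**The forecast.** The forecast differed from my floor and gave figures: 78% for alder, 79% for maple, 72% for larch, with maple highest. On larch it said “deactivation and quench probably speed up more”, and it called that a guess.

**The flasks.** Alder came out highest, at 88.6%. Maple gave 73.9% and larch 25.2%.

    starting material + protic impurity → quenched substrate (k = 6.90 × 10⁻⁴ M⁻¹ s⁻¹, Ea = 51.0 kJ mol⁻¹)
    second substrate + free catalyst ⇌ catalyst intermediate B (K = 24.0 M⁻¹, k = 0.00530 M⁻¹ s⁻¹, Ea = 48.0 kJ mol⁻¹, ΔH = −13.0 kJ mol⁻¹)
    reagent + catalyst intermediate B → free catalyst + second product (k = 0.0410 M⁻¹ s⁻¹, Ea = 61.0 kJ mol⁻¹)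
    starting material + free catalyst ⇌ catalyst intermediate A (K = 49.0 M⁻¹, k = 0.0430 M⁻¹ s⁻¹, Ea = 44.0 kJ mol⁻¹, ΔH = −84.0 kJ mol⁻¹)
    free catalyst → spent catalyst (k = 7.30 × 10⁻⁵ s⁻¹, Ea = 90.0 kJ mol⁻¹)
    reagent + catalyst intermediate A → free catalyst + target (k = 0.0190 M⁻¹ s⁻¹, Ea = 68.0 kJ mol⁻¹)
    (constants at 20 °C)

**Same reckoning.** Alder's Y came to 5.91, and larch's to 1.68. In larch, spent catalyst stood at 100% of the catalyst charged at 10.0 h, and target was still 25.2% at 100 h. I carried larch's Y to the neighbouring flask, which was larch with 0.0030 M of free catalyst. The rule gave 10.1% target. That neighbouring flask held 11.4% target at 10.0 h, with spent catalyst at 100%.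

The runs are calculated for an exercise; noise was put on by code.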